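## Retrosynthetic overview

1. The α-alkylidene-β-hydroxy-γ-butyrolactone is a cyclic Morita–Baylis–Hillman adduct. Lactone C3 is the α-carbon of an enoate (C3=C10′), C4 is an aldehyde-derived carbinol, and the ring oxygen O1 on C5 already tethers the two. The C3–C4 bond is therefore cut first, and the only ring is closed in the last step from the acyclic isomer 21.
2. 21 is cut at the ester C–O bond into acid 13 and (R)-alcohol 18 (C5 from the (S)-glycerate chiral pool, isobutenyl group by Wittig reaction).
3. 13 comes from cross-metathesis with acrylic acid, after Brown allylation of enal 8 (sets C8′), allylic oxidation of neryl ester 6, and esterification of nerol 5 with acid 4.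

Key step: step 15

Remark: lactone atoms are numbered O1, C2 (C=O), C3, C4, C5 and chain atoms C1′–C10′ from the esterified CH2. The target is read as (3E,4S,5R) in the lactone (C4–OH trans to the C5 isobutenyl group) and (2′Z,6′E,8′S) in the chain, with a (2E)-3-methylpent-2-enoate.

## Route

Step 1
Reactants: 1 ethyl but-2-ynoate
Product: 3 ethyl (2E)-3-methylpent-2-enoate, via alkenylcopper adduct 2 (not isolated)
Conditions: EtMgBr, CuBr·SMe2, THF, −78 °C; then 1, −78 °C; aq NH4Cl at −78 °C
Reagents that add atoms: ethylmagnesium bromide, CC[Mg]Br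
Why: Syn-carbocupration of the alkynoate by the organocopper reagent should give the configurationally stable alkenylcopper 2 (ethyl cis to copper), and protonation with retention places the ethyl group trans to the ester, which is the (E)-enoate.

Step 2
Reactants: 3 ethyl (2E)-3-methylpent-2-enoate
Product: 4 (2E)-3-methylpent-2-enoic acid
Conditions: LiOH, THF/H2O, 23 °C; then aq HCl to pH 2
Reagents that add atoms: lithium hydroxide, [Li+].[OH-]
Why: Saponification by acyl–oxygen cleavage should leave the trisubstituted alkene geometry untouched.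

Step 3
Reactants: 4 (2E)-3-methylpent-2-enoic acid; 5 nerol, (2Z)-3,7-dimethylocta-2,6-dien-1-ol
Product: 6 (2Z)-3,7-dimethylocta-2,6-dien-1-yl (2E)-3-methylpent-2-enoate
Conditions: DCC, DMAP (10 mol %), CH2Cl2, 0 → 23 °C
Reagents that add atoms: none
Why: Steglich esterification of a primary allylic alcohol should proceed without touching either alkene geometry.

Step 4
Reactants: 6 (2Z)-3,7-dimethylocta-2,6-dien-1-yl (2E)-3-methylpent-2-enoate
Product: 8 (2Z,6E)-3,7-dimethyl-8-oxoocta-2,6-dien-1-yl (2E)-3-methylpent-2-enoate, via allylic alcohol 7 (not isolated)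
Conditions: SeO2 (20 mol %), t-BuOOH (3 equiv), salicylic acid (10 mol %), CH2Cl2, 23 °C; aqueous wash; then MnO2 (15 equiv), CH2Cl2, 23 °C
Reagents that add atoms: tert-butyl hydroperoxide, CC(C)(C)OO (terminal source of the new oxygen, passed on through selenium dioxide, O=[Se]=O)
Why: Catalytic SeO2 allylic oxidation (ene reaction, then [2,3]-shift) should hydroxylate the (E)-methyl group of the most electron-rich trisubstituted alkene, and MnO2 then converts the allylic alcohol 7 chemoselectively into the (E)-enal.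

Step 5
Reactants: 8 (2Z,6E)-3,7-dimethyl-8-oxoocta-2,6-dien-1-yl (2E)-3-methylpent-2-enoate
Product: 10 (2Z,6E,8S)-8-hydroxy-3,7-dimethylundeca-2,6,10-trien-1-yl (2E)-3-methylpent-2-enoate, via borinate ester 9 (not isolated)
Conditions: (−)-Ipc2B(allyl) (1.3 equiv), Et2O, −78 °C; then NaBO3·4H2O, THF/H2O, 23 °C
Reagents that add atoms: (−)-B-allyldiisopinocampheylborane, C=CCB([C@@H]1C[C@@H]2C[C@@H](C2(C)C)[C@H]1C)[C@@H]1C[C@@H]2C[C@@H](C2(C)C)[C@H]1C
Why: Brown allylboration through a chair Zimmerman–Traxler transition state should be reagent-controlled by the isopinocampheyl groups derived from (+)-α-pinene, giving the (8S)-carbinol as with other conjugated aldehydes, while both esters are inert at −78 °C.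

Step 6
Reactants: 10 (2Z,6E,8S)-8-hydroxy-3,7-dimethylundeca-2,6,10-trien-1-yl (2E)-3-methylpent-2-enoate
Product: 11 (2Z,6E,8S)-8-acetoxy-3,7-dimethylundeca-2,6,10-trien-1-yl (2E)-3-methylpent-2-enoate
Conditions: Ac2O, pyridine, DMAP (5 mol %), CH2Cl2, 0 → 23 °C
Reagents that add atoms: acetic anhydride, CC(=O)OC(C)=O
Why: DMAP-catalysed acetylation of the secondary alcohol proceeds with retention because the C–O bond is not broken.

Step 7
Reactants: 11 (2Z,6E,8S)-8-acetoxy-3,7-dimethylundeca-2,6,10-trien-1-yl (2E)-3-methylpent-2-enoate; 12 acrylic acid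
Product: 13 (2E,5S,6E,10Z)-5-acetoxy-6,10-dimethyl-12-{[(2E)-3-methylpent-2-enoyl]oxy}dodeca-2,6,10-trienoic acid
Conditions: acrylic acid (4 equiv), second-generation Hoveyda–Grubbs catalyst RuCl2(H2IMes)(=CH-C6H4-2-O-i-Pr) (5 mol %), CH2Cl2, 40 °C
Reagents that add atoms: none
Why: Olefin cross-metathesis of the only monosubstituted alkene with an electron-poor acrylic partner should be E-selective, and the trisubstituted alkenes are too hindered to take part.

Step 8
Reactants: 14 methyl (4S)-2,2-dimethyl-1,3-dioxolane-4-carboxylate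
Product: 15 (4S)-2,2-dimethyl-1,3-dioxolane-4-carbaldehyde
Conditions: i-Bu2AlH (1.05 equiv), CH2Cl2, −78 °C; MeOH, then aq KNaC4H4O6
Reagents that add atoms: none
Why: Partial reduction of the ester stops at the aldehyde because the tetrahedral aluminium hemiacetal is stable at −78 °C, and the α-stereocentre is not touched.

Step 9
Reactants: 15 (4S)-2,2-dimethyl-1,3-dioxolane-4-carbaldehyde
Product: 16 (4R)-2,2-dimethyl-4-(2-methylprop-1-en-1-yl)-1,3-dioxolane
Conditions: i-PrPPh3I, n-BuLi, THF, 0 °C; then 15, −78 → 23 °C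
Reagents that add atoms: isopropyltriphenylphosphonium iodide, CC(C)[P+](c1ccccc1)(c1ccccc1)c1ccccc1.[I-]
Why: Wittig olefination with the non-stabilised isopropylidene ylide at low temperature should give the trisubstituted alkene without epimerising the α-alkoxy centre; the descriptor changes from S to R only through the priority switch.

Step 10
Reactants: 16 (4R)-2,2-dimethyl-4-(2-methylprop-1-en-1-yl)-1,3-dioxolane
Product: 17 (2R)-4-methylpent-3-ene-1,2-diol
Conditions: AcOH/H2O (4:1), 23 °C
Reagents that add atoms: none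
Why: Mild acid hydrolysis of the acetonide should free the diol, since the adjacent oxygen disfavours ionisation of the allylic C–O bond.

Step 11
Reactants: 17 (2R)-4-methylpent-3-ene-1,2-diol
Product: 18 (2R)-1-[(tert-butyldimethylsilyl)oxy]-4-methylpent-3-en-2-ol
Conditions: TBSCl (1.05 equiv), imidazole, CH2Cl2, −20 → 0 °C
Reagents that add atoms: tert-butyldimethylsilyl chloride, CC(C)(C)[Si](C)(C)Cl
Why: Silylation should be selective for the primary hydroxyl on steric grounds.

Step 12
Reactants: 13 (2E,5S,6E,10Z)-5-acetoxy-6,10-dimethyl-12-{[(2E)-3-methylpent-2-enoyl]oxy}dodeca-2,6,10-trienoic acid; 18 (2R)-1-[(tert-butyldimethylsilyl)oxy]-4-methylpent-3-en-2-ol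
Product: 19 (2R)-1-[(tert-butyldimethylsilyl)oxy]-4-methylpent-3-en-2-yl (2E,5S,6E,10Z)-5-acetoxy-6,10-dimethyl-12-{[(2E)-3-methylpent-2-enoyl]oxy}dodeca-2,6,10-trienoate
Conditions: DCC, DMAP (10 mol %), CH2Cl2, 0 °C
Reagents that add atoms: none
Why: Steglich esterification acylates the secondary allylic alcohol with retention, and the low temperature with little DMAP should avoid deconjugation of the activated enoic acid.

Step 13
Reactants: 19 (2R)-1-[(tert-butyldimethylsilyl)oxy]-4-methylpent-3-en-2-yl ester of acid 13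
Product: 20 (2R)-1-hydroxy-4-methylpent-3-en-2-yl (2E,5S,6E,10Z)-5-acetoxy-6,10-dimethyl-12-{[(2E)-3-methylpent-2-enoyl]oxy}dodeca-2,6,10-trienoate
Conditions: HF·pyridine, pyridine, THF, 0 °C
Reagents that add atoms: none
Why: Desilylation with buffered hydrogen fluoride avoids the basic alkoxide that would drive 1,2-acyl migration, and leaves the three esters intact.

Step 14
Reactants: 20 (2R)-1-hydroxy-4-methylpent-3-en-2-yl ester of acid 13
Product: 21 (2R)-4-methyl-1-oxopent-3-en-2-yl (2E,5S,6E,10Z)-5-acetoxy-6,10-dimethyl-12-{[(2E)-3-methylpent-2-enoyl]oxy}dodeca-2,6,10-trienoate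
Conditions: Dess–Martin periodinane, pyridine, CH2Cl2, 0 °C; short silica pad, used at once
Reagents that add atoms: none
Why: Buffered Dess–Martin oxidation is the standard non-epimerising route to configurationally labile α-oxygenated aldehydes.

Step 15
Reactants: 21 (2R)-4-methyl-1-oxopent-3-en-2-yl (2E,5S,6E,10Z)-5-acetoxy-6,10-dimethyl-12-{[(2E)-3-methylpent-2-enoyl]oxy}dodeca-2,6,10-trienoate
Product: 23 (2Z,6E,8S)-8-acetoxy-10-[(3E,4S,5R)-4-hydroxy-5-(2-methylprop-1-en-1-yl)-2-oxooxolan-3-ylidene]-3,7-dimethyldeca-2,6-dien-1-yl (2E)-3-methylpent-2-enoate, via phosphonium aldolate 22 (not isolated)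
Conditions: PMe3 (30 mol %), t-AmOH (0.02 M), 23 °C, argon
Reagents that add atoms: none
Why: PMe3 adds reversibly to C10′ of the enoate, the phosphonium enolate closes onto the C4 aldehyde through its α-carbon (lactone C3), and proton transfer followed by E1cB loss of PMe3 restores the C3=C10′ alkene, so aldehyde 21 is isomerised to 23 with the phosphine as the only reagent. The closest known reactions are the trialkylphosphine-catalysed intramolecular Morita–Baylis–Hillman cyclisation of enoate aldehydes and the amine-catalysed closure of acrylates of α-hydroxy aldehydes to α-methylene-β-hydroxy-γ-butyrolactones. The γ-lactone is closed in a 5-(enolendo)-exo-trig aldol mode, the same mode as intramolecular Reformatsky lactonisations through an ester tether. The new C4 stereocentre is controlled by C5: in the envelope transition state the aldehyde oxygen lies anti to the isobutenyl group, and the reversible aldol step lets the cis aldolate revert, so the 4,5-trans (4S,5R) lactone should dominate. The E geometry is expected from the elimination, in which C9′ turns away from the in-plane enolate oxygen, and from phosphine-mediated equilibration of the product; because C10′ is sp3 in intermediate 22, both geometrical isomers of the enoate converge on the same alkene. The step needs chemoselectivity for the β-monosubstituted enoate over the β,β-disubstituted 3-methylpent-2-enoate, which the steric demand of conjugate addition secures, and it needs C5 to keep its configuration, which the weakly basic phosphine in a protic solvent should allow.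

## Compound list

1 | ethyl but-2-ynoate | CC#CC(=O)OCC | starting material
2 | ethyl (2Z)-2-cuprio-3-methylpent-2-enoate (alkenylcopper adduct) | CC/C(C)=C(\[Cu])C(=O)OCC | intermediate
3 | ethyl (2E)-3-methylpent-2-enoate | CC/C(C)=C/C(=O)OCC | intermediate
4 | (2E)-3-methylpent-2-enoic acid | CC/C(C)=C/C(=O)O | intermediate
5 | nerol, (2Z)-3,7-dimethylocta-2,6-dien-1-ol | CC(C)=CCC/C(C)=C\CO | starting material
6 | (2Z)-3,7-dimethylocta-2,6-dien-1-yl (2E)-3-methylpent-2-enoate | CC/C(C)=C/C(=O)OC/C=C(/C)CCC=C(C)C | intermediate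
7 | (2Z,6E)-8-hydroxy-3,7-dimethylocta-2,6-dien-1-yl (2E)-3-methylpent-2-enoate | CC/C(C)=C/C(=O)OC/C=C(/C)CC/C=C(\C)CO | intermediate
8 | (2Z,6E)-3,7-dimethyl-8-oxoocta-2,6-dien-1-yl (2E)-3-methylpent-2-enoate | CC/C(C)=C/C(=O)OC/C=C(/C)CC/C=C(\C)C=O | intermediate
9 | O-diisopinocampheylboryl derivative of 10 (borinate ester) | CC/C(C)=C/C(=O)OC/C=C(/C)CC/C=C(\C)[C@H](CC=C)OB([C@@H]1C[C@@H]2C[C@@H](C2(C)C)[C@H]1C)[C@@H]1C[C@@H]2C[C@@H](C2(C)C)[C@H]1C | intermediate
10 | (2Z,6E,8S)-8-hydroxy-3,7-dimethylundeca-2,6,10-trien-1-yl (2E)-3-methylpent-2-enoate | CC/C(C)=C/C(=O)OC/C=C(/C)CC/C=C(\C)[C@H](CC=C)O | intermediate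
11 | (2Z,6E,8S)-8-acetoxy-3,7-dimethylundeca-2,6,10-trien-1-yl (2E)-3-methylpent-2-enoate | CC/C(C)=C/C(=O)OC/C=C(/C)CC/C=C(\C)[C@H](CC=C)OC(C)=O | intermediate
12 | acrylic acid | C=CC(=O)O | starting material
13 | (2E,5S,6E,10Z)-5-acetoxy-6,10-dimethyl-12-{[(2E)-3-methylpent-2-enoyl]oxy}dodeca-2,6,10-trienoic acid | CC/C(C)=C/C(=O)OC/C=C(/C)CC/C=C(\C)[C@H](C/C=C/C(=O)O)OC(C)=O | intermediate
14 | methyl (4S)-2,2-dimethyl-1,3-dioxolane-4-carboxylate | COC(=O)[C@@H]1COC(C)(C)O1 | starting material
15 | (4S)-2,2-dimethyl-1,3-dioxolane-4-carbaldehyde | O=C[C@@H]1COC(C)(C)O1 | intermediate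
16 | (4R)-2,2-dimethyl-4-(2-methylprop-1-en-1-yl)-1,3-dioxolane | CC(C)=C[C@@H]1COC(C)(C)O1 | intermediate
17 | (2R)-4-methylpent-3-ene-1,2-diol | CC(C)=C[C@@H](O)CO | intermediate
18 | (2R)-1-[(tert-butyldimethylsilyl)oxy]-4-methylpent-3-en-2-ol | CC(C)=C[C@@H](O)CO[Si](C)(C)C(C)(C)C | intermediate
19 | (2R)-1-[(tert-butyldimethylsilyl)oxy]-4-methylpent-3-en-2-yl (2E,5S,6E,10Z)-5-acetoxy-6,10-dimethyl-12-{[(2E)-3-methylpent-2-enoyl]oxy}dodeca-2,6,10-trienoate | CC/C(C)=C/C(=O)OC/C=C(/C)CC/C=C(\C)[C@H](C/C=C/C(=O)O[C@@H](CO[Si](C)(C)C(C)(C)C)C=C(C)C)OC(C)=O | intermediate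
20 | (2R)-1-hydroxy-4-methylpent-3-en-2-yl (2E,5S,6E,10Z)-5-acetoxy-6,10-dimethyl-12-{[(2E)-3-methylpent-2-enoyl]oxy}dodeca-2,6,10-trienoate | CC/C(C)=C/C(=O)OC/C=C(/C)CC/C=C(\C)[C@H](C/C=C/C(=O)O[C@@H](CO)C=C(C)C)OC(C)=O | intermediate
21 | (2R)-4-methyl-1-oxopent-3-en-2-yl (2E,5S,6E,10Z)-5-acetoxy-6,10-dimethyl-12-{[(2E)-3-methylpent-2-enoyl]oxy}dodeca-2,6,10-trienoate | CC/C(C)=C/C(=O)OC/C=C(/C)CC/C=C(\C)[C@H](C/C=C/C(=O)O[C@@H](C=O)C=C(C)C)OC(C)=O | intermediate
22 | zwitterionic 3-[1-(trimethylphosphonio)alkyl] lactone 4-alkoxide (phosphonium aldolate; C3 and C10′ not defined) | CC/C(C)=C/C(=O)OC/C=C(/C)CC/C=C(\C)[C@H](CC([P+](C)(C)C)C1C(=O)O[C@H](C=C(C)C)[C@H]1[O-])OC(C)=O | intermediate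
23 | (2Z,6E,8S)-8-acetoxy-10-[(3E,4S,5R)-4-hydroxy-5-(2-methylprop-1-en-1-yl)-2-oxooxolan-3-ylidene]-3,7-dimethyldeca-2,6-dien-1-yl (2E)-3-methylpent-2-enoate | CC/C(C)=C/C(=O)OC/C=C(/C)CC/C=C(\C)[C@H](C/C=C1/C(=O)O[C@H](C=C(C)C)[C@H]1O)OC(C)=O | target

## Summary and risks

Total step count: 15. Longest linear sequence: 11 steps (steps 1–7, then 12–15).

Steps most likely to fail:

1. Step 15 (key step). The phosphine may add too slowly to the β-alkyl enoate. Enolisation of the α-acyloxy-β,γ-unsaturated aldehyde could erode the C5 configuration or move the alkene into conjugation. The C8′ acetate could be lost by vinylogous elimination, and trans or E control could be incomplete. The fallback sets out from 18 and returns at 23. Acylation of 18 with acryloyl chloride (Et3N, CH2Cl2, −20 °C) should give (2R)-1-[(tert-butyldimethylsilyl)oxy]-4-methylpent-3-en-2-yl prop-2-enoate F1. HF·pyridine then frees (2R)-1-hydroxy-4-methylpent-3-en-2-yl prop-2-enoate F2, and Dess–Martin oxidation gives (2R)-4-methyl-1-oxopent-3-en-2-yl prop-2-enoate F3. DABCO (CH2Cl2, 23 °C) closes the same C3–C4 bond in the much faster unsubstituted acrylate series to give (4S,5R)-4-hydroxy-3-methylidene-5-(2-methylprop-1-en-1-yl)oxolan-2-one F4. Cross-metathesis of F4 with the terminal alkene 11 (second-generation Hoveyda–Grubbs catalyst, 2,6-dichloro-1,4-benzoquinone, CH2Cl2, 40 °C) then attaches the chain E-selectively and gives 23.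

2. Step 13. After desilylation the acyl group may migrate from the secondary to the primary oxygen, and the hydroxy ester must be handled before the labile aldehyde is made. The fallback sets out from 17 and returns at 21, and never passes through a free hydroxy ester. Silylation of 17 with TESCl (imidazole, CH2Cl2, −20 °C) gives (2R)-4-methyl-1-[(triethylsilyl)oxy]pent-3-en-2-ol F5. Esterification with 13 (DCC, DMAP) gives the triethylsilyl analogue of 19, (2R)-4-methyl-1-[(triethylsilyl)oxy]pent-3-en-2-yl (2E,5S,6E,10Z)-5-acetoxy-6,10-dimethyl-12-{[(2E)-3-methylpent-2-enoyl]oxy}dodeca-2,6,10-trienoate F6. Swern conditions ((COCl)2, DMSO, CH2Cl2, −78 → −40 °C; then i-Pr2NEt) then oxidise the primary triethylsilyl ether directly to 21.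

3. Step 4. The allylic oxidation may stall, over-oxidise, or attack other allylic positions, which would give an inseparable mixture. The fallback sets out from 6 and returns at 8. Cross-metathesis of 6 with methacrolein (second-generation Hoveyda–Grubbs catalyst, CH2Cl2, 40 °C) exchanges the isopropylidene terminus, the most accessible trisubstituted alkene, for the (E)-2-methyl enal and gives 8 directly without any selenium chemistry.

## Further compounds

F1 | step 15 | (2R)-1-[(tert-butyldimethylsilyl)oxy]-4-methylpent-3-en-2-yl prop-2-enoate | C=CC(=O)O[C@@H](CO[Si](C)(C)C(C)(C)C)C=C(C)C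
F2 | step 15 | (2R)-1-hydroxy-4-methylpent-3-en-2-yl prop-2-enoate | C=CC(=O)O[C@@H](CO)C=C(C)C
F3 | step 15 | (2R)-4-methyl-1-oxopent-3-en-2-yl prop-2-enoate | C=CC(=O)O[C@@H](C=O)C=C(C)C
F4 | step 15 | (4S,5R)-4-hydroxy-3-methylidene-5-(2-methylprop-1-en-1-yl)oxolan-2-one | C=C1C(=O)O[C@H](C=C(C)C)[C@H]1O
F5 | step 13 | (2R)-4-methyl-1-[(triethylsilyl)oxy]pent-3-en-2-ol | CC(C)=C[C@@H](O)CO[Si](CC)(CC)CC
F6 | step 13 | (2R)-4-methyl-1-[(triethylsilyl)oxy]pent-3-en-2-yl (2E,5S,6E,10Z)-5-acetoxy-6,10-dimethyl-12-{[(2E)-3-methylpent-2-enoyl]oxy}dodeca-2,6,10-trienoate | CC/C(C)=C/C(=O)OC/C=C(/C)CC/C=C(\C)[C@H](C/C=C/C(=O)O[C@@H](CO[Si](CC)(CC)CC)C=C(C)C)OC(C)=O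
F0 | step 4 | none | none
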